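The route rests on reading the chain end, the E C9=C10 alkene beside the tertiary carbinol C11 with its methyl and its acyloxymethyl carbon C12, as the 1,3-oxygen-transposed form of a C10–C11 oxirane of an (E)-2-methylallylic alcohol (C10=C11, hydroxyl on C12). A Sharpless epoxidation of that terminus makes both C–O bonds of this temporary three-membered ring in one operation and fixes C11 by reagent control. Selenide opening at C10 and selenoxide elimination then move the alkene to C9=C10. The precursor is the (E)-allylic alcohol whose cyclohexene ring, taken from (S)-carvone, carries its C5 and C15 oxygens as two different silyl ethers.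

Key step: step 10

Remark: atom numbers are those of the target (ring C1–C6 with the chain on C1, the oxymethyl carbon C15 on C4 and the hydroxyl on C5; chain C7–C12 with methylene C14 on C7 and methyl C13 on C11); TBS = tert-butyldimethylsilyl, TES = triethylsilyl, TESOCH2 = (triethylsilyloxy)methyl.

Step 1
Reactants: 1 (S)-carvone
Product: 2 (5S)-5-(3-chloroprop-1-en-2-yl)-2-methylcyclohex-2-en-1-one
Conditions: Ca(OCl)2, CO2 (solid), CH2Cl2/H2O, 0 °C
Reagents that add atoms: calcium hypochlorite, [Ca+2].[O-]Cl.[O-]Cl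
Why: HOCl made in the flask chlorinates the electron-rich 1,1-disubstituted alkene and a methyl proton is lost (ene-type allylic chlorination), which should spare the electron-poor enone alkene and leave untouched the ring stereocentre that becomes C1.

Step 2
Reactants: 2 (5S)-5-(3-chloroprop-1-en-2-yl)-2-methylcyclohex-2-en-1-one
Product: 3 (1S,5S)-5-(3-chloroprop-1-en-2-yl)-2-methylcyclohex-2-en-1-ol
Conditions: NaBH4, CeCl3·7H2O, MeOH, −78 °C
Reagents that add atoms: none
Why: Luche reduction, in which the cerium-activated carbonyl is attacked 1,2 along the axial trajectory of the half-chair that keeps the C1 side chain equatorial, so the new carbinol centre (C5 of the target, 5S) should form with the hydroxyl cis to the side chain while the allylic chloride stays intact.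

Step 3
Reactants: 3 (1S,5S)-5-(3-chloroprop-1-en-2-yl)-2-methylcyclohex-2-en-1-ol
Product: 4 tert-butyl{[(1S,5S)-5-(3-chloroprop-1-en-2-yl)-2-methylcyclohex-2-en-1-yl]oxy}dimethylsilane
Conditions: TBSOTf, 2,6-lutidine, CH2Cl2, −78 to 0 °C
Reagents that add atoms: tert-butyldimethylsilyl trifluoromethanesulfonate, CC(C)(C)[Si](C)(C)OS(=O)(=O)C(F)(F)F
Why: Silyl triflate silylation of a secondary allylic alcohol with a hindered pyridine base, chosen so that no nucleophile able to displace the allylic chloride is present.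

Step 4
Reactants: 4 tert-butyl{[(1S,5S)-5-(3-chloroprop-1-en-2-yl)-2-methylcyclohex-2-en-1-yl]oxy}dimethylsilane
Product: 5 [(4S,6S)-6-(TBSO)-4-(3-chloroprop-1-en-2-yl)cyclohex-1-en-1-yl]methanol
Conditions: SeO2 (0.5 equiv), t-BuOOH, CH2Cl2, 0 °C to rt
Reagents that add atoms: selenium dioxide, O=[Se]=O (oxygen carrier); tert-butyl hydroperoxide, CC(C)(C)OO (terminal oxidant)
Why: Riley-type allylic oxidation (ene reaction of SeO2 at C3, then [2,3]-sigmatropic shift) should put oxygen on the methyl group at the more substituted end of the trisubstituted ring alkene, the only unoxidised allylic position there, while the side-chain alkene is deactivated by its chloromethyl group and the catalytic regime should stop largely at the alcohol.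

Step 5
Reactants: 5 [(4S,6S)-6-(TBSO)-4-(3-chloroprop-1-en-2-yl)cyclohex-1-en-1-yl]methanol
Product: 6 triethyl{[(4S,6S)-6-(TBSO)-4-(3-chloroprop-1-en-2-yl)cyclohex-1-en-1-yl]methoxy}silane
Conditions: TESCl, imidazole, CH2Cl2, 0 °C
Reagents that add atoms: chlorotriethylsilane, CC[Si](Cl)(CC)CC
Why: Standard silylation of a primary alcohol, the triethylsilyl group being chosen because it can later be taken off O15 without disturbing the secondary TBS ether on O5.

Step 6
Reactants: 6 triethyl{[(4S,6S)-6-(TBSO)-4-(3-chloroprop-1-en-2-yl)cyclohex-1-en-1-yl]methoxy}silane; 7 tert-butyl acetate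
Product: 9 tert-butyl 4-[(1S,5S)-5-(TBSO)-4-(TESOCH2)cyclohex-3-en-1-yl]pent-4-enoate, via lithium enolate of tert-butyl acetate 8 (not isolated)
Conditions: 7, LiN(i-Pr)2, THF, −78 °C; then 6, DMPU, −78 to 0 °C
Reagents that add atoms: tert-butyl acetate (7), CC(=O)OC(C)(C)C
Why: Ester enolate alkylation, in which the non-self-condensing lithium enolate displaces the primary allylic chloride to form C8–C9, and because the 2-substituted allyl unit is symmetric, direct and allylically transposed substitution give the same product.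

Step 7
Reactants: 9 tert-butyl 4-[(1S,5S)-5-(TBSO)-4-(TESOCH2)cyclohex-3-en-1-yl]pent-4-enoate
Product: 10 4-[(1S,5S)-5-(TBSO)-4-(TESOCH2)cyclohex-3-en-1-yl]pent-4-enal
Conditions: i-Bu2AlH (1.1 equiv), CH2Cl2, −78 °C; MeOH quench
Reagents that add atoms: none
Why: Partial reduction of a tert-butyl ester, whose aluminium hemiacetal should persist at −78 °C so that the aldehyde is released only on work-up, the silyl ethers and alkenes being inert.

Step 8
Reactants: 10 4-[(1S,5S)-5-(TBSO)-4-(TESOCH2)cyclohex-3-en-1-yl]pent-4-enal; 11 ethyl 2-(triphenylphosphoranylidene)propanoate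
Product: 12 ethyl (2E)-2-methyl-6-[(1S,5S)-5-(TBSO)-4-(TESOCH2)cyclohex-3-en-1-yl]hepta-2,6-dienoate
Conditions: 11 (1.5 equiv), CH2Cl2, rt
Reagents that add atoms: ethyl 2-(triphenylphosphoranylidene)propanoate (11), CCOC(=O)C(C)=P(c1ccccc1)(c1ccccc1)c1ccccc1
Why: Wittig olefination with a stabilised α-methyl ylide, which should give the (E)-trisubstituted enoate (chain trans to the ester) and so the C10=C11 geometry that the epoxidation needs.

Step 9
Reactants: 12 ethyl (2E)-2-methyl-6-[(1S,5S)-5-(TBSO)-4-(TESOCH2)cyclohex-3-en-1-yl]hepta-2,6-dienoate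
Product: 13 (2E)-2-methyl-6-[(1S,5S)-5-(TBSO)-4-(TESOCH2)cyclohex-3-en-1-yl]hepta-2,6-dien-1-ol
Conditions: i-Bu2AlH (2.5 equiv), CH2Cl2, −78 °C
Reagents that add atoms: none
Why: 1,2-Reduction of an α,β-unsaturated ester by two hydrides from i-Bu2AlH should give the (E)-allylic alcohol without change of alkene geometry or loss of a silyl ether.

Step 10
Reactants: 13 (2E)-2-methyl-6-[(1S,5S)-5-(TBSO)-4-(TESOCH2)cyclohex-3-en-1-yl]hepta-2,6-dien-1-ol
Product: 14 [(2S,3S)-2-methyl-3-{3-[(1S,5S)-5-(TBSO)-4-(TESOCH2)cyclohex-3-en-1-yl]but-3-en-1-yl}oxiran-2-yl]methanol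
Conditions: Ti(Oi-Pr)4 (10 mol %), L-(+)-diethyl tartrate (12 mol %), t-BuOOH (2 equiv, in decane), 4 Å molecular sieves, CH2Cl2, −20 °C
Reagents that add atoms: tert-butyl hydroperoxide, CC(C)(C)OO
Why: The tetravalent titanium tartrate dimer exchanges isopropoxide ligands for the C12 alkoxide of 13 and for tert-butyl peroxide, and the activated peroxide oxygen is then transferred within the complex to C10=C11 in a concerted step. This is the Katsuki–Sharpless asymmetric epoxidation, whose closest precedent is its use on (E)-2-methylalk-2-en-1-ols. The oxirane, the only ring formed, closes in a [2+1] fashion by suprafacial delivery of one oxygen atom to both alkene carbons (C10–O and C11–O made together), so the E geometry is carried over as the trans relationship of C9 and C12. C10 and C11 are set by the L-(+)-tartrate ligand (reagent control), which for this substitution pattern should direct oxygen to the enantioface that gives the (2S,3S)-epoxy alcohol; this is the C11 arrangement of the target, whose descriptor becomes R only because C10 later loses its oxygen, and the relative configuration of the two centres follows from the alkene geometry. The step needs site selectivity among three alkenes and enantioface selectivity: only C10=C11 has a free allylic hydroxyl to anchor the metal, whereas the ring alkene has both neighbouring oxygens silylated and C7=C14 has no hydroxyl within reach, so neither should react with t-BuOOH at −20 °C. Facial selectivity is imposed by the catalyst and should be independent of the remote ring stereocentres C1 and C5.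

Step 11
Reactants: 14 [(2S,3S)-2-methyl-3-{3-[(1S,5S)-5-(TBSO)-4-(TESOCH2)cyclohex-3-en-1-yl]but-3-en-1-yl}oxiran-2-yl]methanol
Product: 17 (2R,3E)-2-methyl-6-[(1S,5S)-5-(TBSO)-4-(TESOCH2)cyclohex-3-en-1-yl]hepta-3,6-diene-1,2-diol, via hydroxy selenide 15 (not isolated), via selenoxide 16 (not isolated)
Conditions: PhSeSePh, NaBH4, EtOH, rt to 50 °C; then 30% H2O2, pyridine, THF, 0 °C to rt
Reagents that add atoms: none
Why: Selenide opening of an epoxide followed by selenoxide syn-elimination, in which PhSe− should attack the secondary C10 by SN2 (inversion) and not the fully substituted C11, and the selenoxide can eliminate only toward C9 because C11 has no hydrogen, so the oxygen stays on C11 with its configuration intact (now 11R) and the C9=C10 alkene should form with E geometry.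

Step 12
Reactants: 17 (2R,3E)-2-methyl-6-[(1S,5S)-5-(TBSO)-4-(TESOCH2)cyclohex-3-en-1-yl]hepta-3,6-diene-1,2-diol
Product: 18 (2R,3E)-6-[(1S,5S)-5-(TBSO)-4-(hydroxymethyl)cyclohex-3-en-1-yl]-2-methylhepta-3,6-diene-1,2-diol
Conditions: PPTS, MeOH/CH2Cl2, 0 °C
Reagents that add atoms: none
Why: Acid-catalysed methanolysis is much faster for a primary triethylsilyl ether than for a secondary TBS ether, and PPTS at 0 °C is too weak an acid to ionise the tertiary allylic alcohol.

Step 13
Reactants: 18 (2R,3E)-6-[(1S,5S)-5-(TBSO)-4-(hydroxymethyl)cyclohex-3-en-1-yl]-2-methylhepta-3,6-diene-1,2-diol; 19 isobutyryl chloride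
Product: 20 {(4S,6S)-6-(TBSO)-4-[(4E,6R)-6-hydroxy-6-methyl-7-(2-methylpropanoyloxy)hepta-1,4-dien-2-yl]cyclohex-1-en-1-yl}methyl 2-methylpropanoate
Conditions: 19 (2.4 equiv), pyridine, CH2Cl2, 0 °C to rt
Reagents that add atoms: isobutyryl chloride (19), CC(C)C(Cl)=O
Why: Acylation with an acid chloride and pyridine should take place only at the two primary hydroxyls on C12 and C15, since the tertiary C11 hydroxyl is too hindered under these conditions and O5 is still silylated.

Step 14
Reactants: 20 {(4S,6S)-6-(TBSO)-4-[(4E,6R)-6-hydroxy-6-methyl-7-(2-methylpropanoyloxy)hepta-1,4-dien-2-yl]cyclohex-1-en-1-yl}methyl 2-methylpropanoate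
Product: 21 {(4S,6S)-6-hydroxy-4-[(4E,6R)-6-hydroxy-6-methyl-7-(2-methylpropanoyloxy)hepta-1,4-dien-2-yl]cyclohex-1-en-1-yl}methyl 2-methylpropanoate (CNP0599657.1)
Conditions: HF·pyridine, pyridine, THF, 0 °C to rt
Reagents that add atoms: none
Why: Fluoride-mediated desilylation under buffered, weakly acidic conditions should remove the last silyl group without base-induced acyl migration (O15 to O5 or O12 to O11) and without ionising either allylic alcohol.

Compound list
1 | (S)-carvone | C=C(C)[C@H]1CC=C(C)C(=O)C1 | starting material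
2 | (5S)-5-(3-chloroprop-1-en-2-yl)-2-methylcyclohex-2-en-1-one | C=C(CCl)[C@H]1CC=C(C)C(=O)C1 | intermediate
3 | (1S,5S)-5-(3-chloroprop-1-en-2-yl)-2-methylcyclohex-2-en-1-ol | C=C(CCl)[C@H]1CC=C(C)[C@@H](O)C1 | intermediate
4 | tert-butyl{[(1S,5S)-5-(3-chloroprop-1-en-2-yl)-2-methylcyclohex-2-en-1-yl]oxy}dimethylsilane | C=C(CCl)[C@H]1CC=C(C)[C@@H](O[Si](C)(C)C(C)(C)C)C1 | intermediate
5 | [(4S,6S)-6-(TBSO)-4-(3-chloroprop-1-en-2-yl)cyclohex-1-en-1-yl]methanol | C=C(CCl)[C@H]1CC=C(CO)[C@@H](O[Si](C)(C)C(C)(C)C)C1 | intermediate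
6 | triethyl{[(4S,6S)-6-(TBSO)-4-(3-chloroprop-1-en-2-yl)cyclohex-1-en-1-yl]methoxy}silane | C=C(CCl)[C@H]1CC=C(CO[Si](CC)(CC)CC)[C@@H](O[Si](C)(C)C(C)(C)C)C1 | intermediate
7 | tert-butyl acetate | CC(=O)OC(C)(C)C | starting material
8 | lithium enolate of tert-butyl acetate (formed in the flask, not isolated) | C=C(O[Li])OC(C)(C)C | intermediate
9 | tert-butyl 4-[(1S,5S)-5-(TBSO)-4-(TESOCH2)cyclohex-3-en-1-yl]pent-4-enoate | C=C(CCC(=O)OC(C)(C)C)[C@H]1CC=C(CO[Si](CC)(CC)CC)[C@@H](O[Si](C)(C)C(C)(C)C)C1 | intermediate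
10 | 4-[(1S,5S)-5-(TBSO)-4-(TESOCH2)cyclohex-3-en-1-yl]pent-4-enal | C=C(CCC=O)[C@H]1CC=C(CO[Si](CC)(CC)CC)[C@@H](O[Si](C)(C)C(C)(C)C)C1 | intermediate
11 | ethyl 2-(triphenylphosphoranylidene)propanoate | CCOC(=O)C(C)=P(c1ccccc1)(c1ccccc1)c1ccccc1 | starting material
12 | ethyl (2E)-2-methyl-6-[(1S,5S)-5-(TBSO)-4-(TESOCH2)cyclohex-3-en-1-yl]hepta-2,6-dienoate | C=C(CC/C=C(\C)C(=O)OCC)[C@H]1CC=C(CO[Si](CC)(CC)CC)[C@@H](O[Si](C)(C)C(C)(C)C)C1 | intermediate
13 | (2E)-2-methyl-6-[(1S,5S)-5-(TBSO)-4-(TESOCH2)cyclohex-3-en-1-yl]hepta-2,6-dien-1-ol | C=C(CC/C=C(\C)CO)[C@H]1CC=C(CO[Si](CC)(CC)CC)[C@@H](O[Si](C)(C)C(C)(C)C)C1 | intermediate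
14 | [(2S,3S)-2-methyl-3-{3-[(1S,5S)-5-(TBSO)-4-(TESOCH2)cyclohex-3-en-1-yl]but-3-en-1-yl}oxiran-2-yl]methanol | C=C(CC[C@@H]2O[C@@]2(C)CO)[C@H]1CC=C(CO[Si](CC)(CC)CC)[C@@H](O[Si](C)(C)C(C)(C)C)C1 | intermediate
15 | (2S,3R)-2-methyl-3-(phenylselanyl)-6-[(1S,5S)-5-(TBSO)-4-(TESOCH2)cyclohex-3-en-1-yl]hept-6-ene-1,2-diol (not isolated) | C=C(CC[C@@H]([Se]c2ccccc2)[C@@](C)(O)CO)[C@H]1CC=C(CO[Si](CC)(CC)CC)[C@@H](O[Si](C)(C)C(C)(C)C)C1 | intermediate
16 | selenoxide of 15, both configurations at selenium (not isolated) | C=C(CC[C@@H]([Se](=O)c2ccccc2)[C@@](C)(O)CO)[C@H]1CC=C(CO[Si](CC)(CC)CC)[C@@H](O[Si](C)(C)C(C)(C)C)C1 | intermediate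
17 | (2R,3E)-2-methyl-6-[(1S,5S)-5-(TBSO)-4-(TESOCH2)cyclohex-3-en-1-yl]hepta-3,6-diene-1,2-diol | C=C(C/C=C/[C@@](C)(O)CO)[C@H]1CC=C(CO[Si](CC)(CC)CC)[C@@H](O[Si](C)(C)C(C)(C)C)C1 | intermediate
18 | (2R,3E)-6-[(1S,5S)-5-(TBSO)-4-(hydroxymethyl)cyclohex-3-en-1-yl]-2-methylhepta-3,6-diene-1,2-diol | C=C(C/C=C/[C@@](C)(O)CO)[C@H]1CC=C(CO)[C@@H](O[Si](C)(C)C(C)(C)C)C1 | intermediate
19 | isobutyryl chloride (2-methylpropanoyl chloride) | CC(C)C(Cl)=O | starting material
20 | {(4S,6S)-6-(TBSO)-4-[(4E,6R)-6-hydroxy-6-methyl-7-(2-methylpropanoyloxy)hepta-1,4-dien-2-yl]cyclohex-1-en-1-yl}methyl 2-methylpropanoate | C=C(C/C=C/[C@@](C)(O)COC(=O)C(C)C)[C@H]1CC=C(COC(=O)C(C)C)[C@@H](O[Si](C)(C)C(C)(C)C)C1 | intermediate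
21 | {(4S,6S)-6-hydroxy-4-[(4E,6R)-6-hydroxy-6-methyl-7-(2-methylpropanoyloxy)hepta-1,4-dien-2-yl]cyclohex-1-en-1-yl}methyl 2-methylpropanoate (CNP0599657.1) | C=C(C/C=C/[C@@](C)(O)COC(=O)C(C)C)[C@H]1CC=C(COC(=O)C(C)C)[C@@H](O)C1 | target

Total step count: 14. Longest linear sequence: 14 steps, from (S)-carvone (1) to 21.

Steps most likely to fail

First, step 4. The oxidant may also attack the C7=C14 alkene in an ene reaction (oxidation at C1–H or at the chloromethyl carbon), and the new C15 alcohol may be oxidised further. The fallback sets out from 4 and comes back at 5, with oxygen brought in through the ring alkene instead of a C–H bond. mCPBA (NaHCO3, CH2Cl2, 0 °C) should epoxidise only the more electron-rich trisubstituted alkene, anti to the silyloxy group, to give the 3,4-epoxide F1; the configuration at the two oxirane carbons is of no consequence. Diethylaluminium 2,2,6,6-tetramethylpiperidide (from lithium 2,2,6,6-tetramethylpiperidide and Et2AlCl, toluene, 0 °C) should then remove a methyl proton and open the oxirane to the exocyclic allylic alcohol F2. Catalytic Ph3SiOReO3 (Et2O, 0 °C) would transpose the hydroxyl from C3 to C15, the equilibrium being expected to favour the trisubstituted ring alkene with the primary alcohol, which is 5.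

Second, step 11. Under the basic selenide conditions the free C12 alkoxide may shift the oxirane to C11–C12 (Payne rearrangement) before the slow SN2 attack at C10, next to the quaternary C11, has occurred; the selenide then enters at C12 and cannot eliminate. The fallback sets out from 14 and comes back at 20, with C12 acylated before the epoxide is opened. Acylation of 14 with 19 and pyridine gives the epoxy isobutyrate F3, in which no alkoxide can form. PhSeSePh/NaBH4 in EtOH should give the hydroxy selenide ester F4 (not isolated) and H2O2/pyridine the selenoxide ester F5 (not isolated), which eliminates to the tertiary allylic alcohol ester F6. PPTS in MeOH removes the triethylsilyl group to give the primary alcohol F7, and a second acylation with 19 and pyridine gives 20. The fallback is one step longer.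

Third, step 6. Displacement of the allylic chloride by the ester enolate may be sluggish, which would leave time for decomposition and self-condensation of the enolate on warming. The fallback sets out from 6 and comes back at 10 with a smaller, more nucleophilic two-carbon donor and the same step count. Lithioacetonitrile (CH3CN, n-BuLi, THF, −78 °C) should alkylate 6 to give the nitrile F8. i-Bu2AlH (toluene, −78 °C) reduces it to the aldimine F9 (formed as its N-aluminium derivative, not isolated), which is hydrolysed to aldehyde 10 on work-up with an aqueous pH 5 buffer that the silyl ethers should tolerate.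

Further compounds
F1 | step 4 | 3,4-epoxide of 4 (oxirane anti to the silyloxy group) | C=C(CCl)[C@H]1C[C@@H]2O[C@]2(C)[C@@H](O[Si](C)(C)C(C)(C)C)C1
F2 | step 4 | 5-(3-chloroprop-1-en-2-yl)-3-(TBSO)-2-methylidenecyclohexan-1-ol (hydroxyl on C3 and exocyclic methylene on C4 in target numbering) | C=C(CCl)[C@H]1C[C@H](O)C(=C)[C@@H](O[Si](C)(C)C(C)(C)C)C1
F3 | step 11 | [(2S,3S)-2-methyl-3-{3-[(1S,5S)-5-(TBSO)-4-(TESOCH2)cyclohex-3-en-1-yl]but-3-en-1-yl}oxiran-2-yl]methyl 2-methylpropanoate | C=C(CC[C@@H]2O[C@@]2(C)COC(=O)C(C)C)[C@H]1CC=C(CO[Si](CC)(CC)CC)[C@@H](O[Si](C)(C)C(C)(C)C)C1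
F4 | step 11 | (2S,3R)-2-hydroxy-2-methyl-3-(phenylselanyl)-6-[(1S,5S)-5-(TBSO)-4-(TESOCH2)cyclohex-3-en-1-yl]hept-6-en-1-yl 2-methylpropanoate (not isolated) | C=C(CC[C@@H]([Se]c2ccccc2)[C@@](C)(O)COC(=O)C(C)C)[C@H]1CC=C(CO[Si](CC)(CC)CC)[C@@H](O[Si](C)(C)C(C)(C)C)C1
F5 | step 11 | selenoxide of F4, both configurations at selenium (not isolated) | C=C(CC[C@@H]([Se](=O)c2ccccc2)[C@@](C)(O)COC(=O)C(C)C)[C@H]1CC=C(CO[Si](CC)(CC)CC)[C@@H](O[Si](C)(C)C(C)(C)C)C1
F6 | step 11 | (2R,3E)-2-hydroxy-2-methyl-6-[(1S,5S)-5-(TBSO)-4-(TESOCH2)cyclohex-3-en-1-yl]hepta-3,6-dien-1-yl 2-methylpropanoate | C=C(C/C=C/[C@@](C)(O)COC(=O)C(C)C)[C@H]1CC=C(CO[Si](CC)(CC)CC)[C@@H](O[Si](C)(C)C(C)(C)C)C1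
F7 | step 11 | (2R,3E)-2-hydroxy-6-[(1S,5S)-5-(TBSO)-4-(hydroxymethyl)cyclohex-3-en-1-yl]-2-methylhepta-3,6-dien-1-yl 2-methylpropanoate | C=C(C/C=C/[C@@](C)(O)COC(=O)C(C)C)[C@H]1CC=C(CO)[C@@H](O[Si](C)(C)C(C)(C)C)C1
F8 | step 6 | 4-[(1S,5S)-5-(TBSO)-4-(TESOCH2)cyclohex-3-en-1-yl]pent-4-enenitrile | C=C(CCC#N)[C@H]1CC=C(CO[Si](CC)(CC)CC)[C@@H](O[Si](C)(C)C(C)(C)C)C1
F9 | step 6 | 4-[(1S,5S)-5-(TBSO)-4-(TESOCH2)cyclohex-3-en-1-yl]pent-4-en-1-imine (not isolated) | C=C(CCC=N)[C@H]1CC=C(CO[Si](CC)(CC)CC)[C@@H](O[Si](C)(C)C(C)(C)C)C1
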